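With time the substrate falls along one curve in both earlier runs: at 0.050 M and at 0.075 M the readings stand at 71 % and 71 % after 1.00 min, then at 45 % and 44 % after 2.50 min.

| setting | noon | autumn | violet | blue |
|---|---|---|---|---|
| substrate | 0.050 M | 0.075 M | 0.10 M | 0.10 M |
| remark | run made earlier | run made earlier |  |  |
| time |  |  | 3.0 min | 2.0 min |

| run | time / min | intermediate B / % | intermediate A / % | target / % | substrate / % | side product A / % |
|---|---|---|---|---|---|---|
| noon | 0.200 | 2 | 5 | 0 | 90 | 0 |
| noon | 0.333 | 0 | 5 | 0 | 89 | 0 |
| noon | 0.417 | 1 | 7 | 2 | 86 | 0 |
| noon | 0.667 | 4 | 7 | 0 | 79 | 0 |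
| noon | 1.00 | 6 | 9 | 0 | 71 | 1 |
| noon | 1.50 | 8 | 11 | 1 | 59 | 1 |
| noon | 2.50 | 6 | 23 | 0 | 45 | 2 |
| autumn | 0.167 | 1 | 1 | 0 | 95 | 3 |
| autumn | 0.333 | 4 | 3 | 2 | 87 | 1 |
| autumn | 0.667 | 5 | 7 | 1 | 78 | 0 |
| autumn | 1.00 | 8 | 6 | 2 | 71 | 1 |
| autumn | 1.33 | 7 | 13 | 0 | 63 | 0 |
| autumn | 2.00 | 8 | 16 | 0 | 52 | 2 |
| autumn | 2.50 | 8 | 21 | 0 | 44 | 0 |

(readings scatter by 1.5 percentage points)

- a reading or a percentage of target counts all its forms, free or not
- a reading of substrate is of its free form alone

- which of these there is most of at the end, counted by the substrate in it, violet (side product A / intermediate A / intermediate B / substrate)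
- which of these there is most of at the end, counted by the substrate in it, blue (side product A / intermediate A / intermediate B / substrate)
- the largest of these amounts at the end, in percent of the substrate charged, violet
- the largest of these amounts at the end, in percent of the substrate charged, blue

The quantity to carry is the apparent first-order constant, the logarithm of charged over left [substrate] divided by the time, which the noon reading at 1.00 min gives as 0.342 /min. The last stretch of the noon run reads slower, 0.271 /min, so the loss seems to ease, though each reading scatters by 1.5 percentage points. My own bracket follows from this, and both its ends carry the scatter of the readings behind them. Holding the early constant from the start gives a lower bound of 35.8 % for violet and 50.4 % for blue, while running on from the noon readings with the slower constant gives an upper bound of 39.3 % and 51.5 %. Intermediate A, extended along its noon rise, reaches 29.0 % in violet, less than the lower bound, so substrate should lead.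

The forecast, seeing “no visible dependence on concentration”, names substrate for violet and substrate for blue, with 37.5 % (33 % to 42 %) and 52 % (47 % to 57 %). Its violet value lies inside my bracket, and its blue value lies 0.50 points above it.

Violet gives substrate at 38.6 % and blue substrate at 50.8 %, both within the bracket.

    substrate → intermediate A (k = 0.00200 /s)
    substrate ⇌ intermediate B (K = 0.240, k = 0.00160 /s)
    intermediate A → intermediate C (k = 4.30 × 10⁻⁴ /s)
    intermediate C → intermediate D (k = 0.00160 /s)
    intermediate D → target (k = 3.20 × 10⁻⁴ /s)
    intermediate C → side product A (k = 0.0950 /s)
    substrate + target ⇌ idle adduct, settled at all times (K = 12.0 /M)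
    substrate ⇌ dormant form (K = 4.10, k = 0.00280 /s)
    substrate + intermediate C → side product B (k = 0.00610 /M/s)

Of the two settings tried, it is the time that has to move for the forecast to fail in violet: violet's substrate has moved 6 points at 2.46 min or 3.70 min with all amounts held, yet stays within that at least from 0.0125 M to 0.80 M of charge with the time held. Over its 3.0 min, violet's own apparent constant comes to 0.317 /min. Left until 12 min, the violet flask holds 10.3 % of substrate against the 1.65 % the carried constant gives, with 43.3 % of dormant form beside it.

The data were generated by integration for an exercise; the scatter is artificial.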